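Assumption: the target has no stereocentre (it is achiral), so no configuration has to be set and the SMILES is taken as drawn.

**Retrosynthetic overview**
1. Cut the ArCH2–Ar' bond: ring A as a para-quinone methide (from Mannich base 6) plus the acylphloroglucinol 8.
2. Mannich base 6 comes from phenol 5; its OH is both a target substituent and the para-activator for aminomethylation and quinone-methide formation.
3. Key disconnection: the aryl C–OH bond of 5, made by ketone-directed ortho C–H hydroxylation of ketone 3 (proposed on a new substrate class).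
4. Ketone 3 comes from 2,5-dimethylanisole and butanoyl chloride; 8 comes from 2-methylphloroglucinol and the same acid chloride.
5. No ring is formed; both benzene rings are bought.

**Route**

Step 1
Reactants: 1 2,5-dimethylanisole; 2 butanoyl chloride
Product: 3 1-(4-methoxy-2,5-dimethylphenyl)butan-1-one
Conditions: AlCl3 (1.2 equiv), CH2Cl2, 0 °C to rt
Reagents that add atoms: none
Why: Friedel–Crafts acylation goes para to the methoxy group, since the only ortho site is less activated and more hindered.

Step 2
Reactants: 3 1-(4-methoxy-2,5-dimethylphenyl)butan-1-one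
Product: 5 1-(2-hydroxy-4-methoxy-3,6-dimethylphenyl)butan-1-one, via aryl trifluoroacetate 4 (not isolated)
Conditions: [RuCl2(p-cymene)]2 (5 mol %), PhI(OCOCF3)2 (1.5 equiv), TFA/TFAA 3:1, 80 °C; then H2O/THF, rt
Reagents that add atoms: [bis(trifluoroacetoxy)iodo]benzene, FC(F)(F)C(=O)OI(OC(=O)C(F)(F)F)c1ccccc1
Why: Proposed new method: the ketone oxygen binds Ru(II) trifluoroacetate and delivers it to the only ortho C–H by carboxylate-assisted cycloruthenation (five-membered ruthenacycle), PhI(OCOCF3)2 oxidises this to Ru(IV), and C–O reductive elimination gives trifluoroacetate 4, whose electron-poor ester shields the new phenol from over-oxidation until aqueous hydrolysis; the closest known reaction type is Ru(II)- or Pd(II)-catalysed ketone-directed ortho C–H hydroxylation of simple aryl ketones, which to my knowledge has not been shown for a ketone with one ortho position blocked by methyl and the remaining ortho C–H flanked by a second methyl on an oxidation-prone anisole ring.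

Step 3
Reactants: 5 1-(2-hydroxy-4-methoxy-3,6-dimethylphenyl)butan-1-one
Product: 6 1-[3-[(dimethylamino)methyl]-6-hydroxy-4-methoxy-2,5-dimethylphenyl]butan-1-one
Conditions: Eschenmoser's salt (1.2 equiv), K2CO3 (1.2 equiv), MeCN, rt to 50 °C
Reagents that add atoms: N,N-dimethylmethyleneiminium iodide (Eschenmoser's salt), C=[N+](C)C.[I-]
Why: Mannich aminomethylation of the phenoxide with a preformed iminium ion occurs at the only free ring carbon, which is para to the phenol oxygen and ortho to OMe.

Step 4
Reactants: 7 2-methylbenzene-1,3,5-triol; 2 butanoyl chloride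
Product: 8 1-(2,4,6-trihydroxy-3-methylphenyl)butan-1-one
Conditions: AlCl3 (4 equiv), 2 (1.0 equiv), PhNO2, 0 °C then 65 °C
Reagents that add atoms: none
Why: Friedel–Crafts C-acylation of the phloroglucinol at one of its two equivalent free positions stops at the mono-ketone because the chelated acyl group deactivates the ring and only one equivalent of 2 is used.

Step 5
Reactants: 6 1-[3-[(dimethylamino)methyl]-6-hydroxy-4-methoxy-2,5-dimethylphenyl]butan-1-one; 8 1-(2,4,6-trihydroxy-3-methylphenyl)butan-1-one
Product: 10 1-[3-[(3-butanoyl-2,4,6-trihydroxy-5-methylphenyl)methyl]-6-hydroxy-4-methoxy-2,5-dimethylphenyl]butan-1-one, via para-quinone methide 9 (not isolated)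
Conditions: 8 (1.3 equiv), 1,4-dioxane, 100 °C, N2 sweep
Reagents that add atoms: none
Why: Thermal loss of Me2NH from the para-hydroxybenzylamine (Mannich-base amine exchange) gives quinone methide 9, which the only free ring carbon of 8 attacks in a 1,6-addition, and both rings rearomatise.

**Compound list**
1 | 2,5-dimethylanisole (1-methoxy-2,5-dimethylbenzene) | COc1cc(C)ccc1C | starting material
2 | butanoyl chloride | CCCC(=O)Cl | starting material
3 | 1-(4-methoxy-2,5-dimethylphenyl)butan-1-one | CCCC(=O)c1cc(C)c(OC)cc1C | intermediate
4 | 2-butanoyl-5-methoxy-3,6-dimethylphenyl 2,2,2-trifluoroacetate | CCCC(=O)c1c(OC(=O)C(F)(F)F)c(C)c(OC)cc1C | intermediate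
5 | 1-(2-hydroxy-4-methoxy-3,6-dimethylphenyl)butan-1-one | CCCC(=O)c1c(O)c(C)c(OC)cc1C | intermediate
6 | 1-[3-[(dimethylamino)methyl]-6-hydroxy-4-methoxy-2,5-dimethylphenyl]butan-1-one | CCCC(=O)c1c(C)c(CN(C)C)c(OC)c(C)c1O | intermediate
7 | 2-methylbenzene-1,3,5-triol (2-methylphloroglucinol) | Cc1c(O)cc(O)cc1O | starting material
8 | 1-(2,4,6-trihydroxy-3-methylphenyl)butan-1-one | CCCC(=O)c1c(O)cc(O)c(C)c1O | intermediate
9 | 2-butanoyl-5-methoxy-3,6-dimethyl-4-methylidenecyclohexa-2,5-dien-1-one | CCCC(=O)C1=C(C)C(=C)C(OC)=C(C)C1=O | intermediate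
10 | 1-[3-[(3-butanoyl-2,4,6-trihydroxy-5-methylphenyl)methyl]-6-hydroxy-4-methoxy-2,5-dimethylphenyl]butan-1-one | CCCC(=O)c1c(C)c(Cc2c(O)c(C)c(O)c(C(=O)CCC)c2O)c(OC)c(C)c1O | target

**Step count**
Total steps: 5. Longest linear sequence: 4 (steps 1, 2, 3, 5).

**Three steps most likely to fail**

Step 2 (the proposed new C–H hydroxylation). The reacting C–H is buttressed by a methyl group, and the 2-methyl group twists the carbonyl out of the ring plane. PhI(OCOCF3)2 could also oxidise the anisole ring without direction at the position ortho to OMe, or oxidise the ketone α-carbon. The fallback uses known chemistry and buys the second oxygen instead of making it. It sets out from butanoyl chloride 2, which acylates commercial 2,5-dimethylbenzene-1,3-diol F1 (AlCl3, PhNO2, 60 °C; the two free positions are equivalent) to 1-(2,4-dihydroxy-3,6-dimethylphenyl)butan-1-one F2. MeI (1.05 equiv) and K2CO3 in acetone at rt then methylate only the 4-OH, because the 2-OH is locked in a hydrogen bond to the carbonyl. This comes back to the route at 5.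

Step 3 (Mannich reaction). The hydrogen-bonded phenol is a weak nucleophile, and the free position is flanked by OMe and methyl. The fallback sets out from 5 and replaces aminomethylation by Blanc chloromethylation (paraformaldehyde, HCl gas, AcOH, 50 °C), giving 1-[3-(chloromethyl)-6-hydroxy-4-methoxy-2,5-dimethylphenyl]butan-1-one F3. Diarylmethane by-products cannot form because 5 has only one free ring position. F3 then benzylates 8 in a Friedel–Crafts alkylation (ZnCl2 10 mol %, 1,4-dioxane, 50 °C) and comes back to the route directly at 10, bypassing 6.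

Step 5 (thermal union). The quinone methide may form too slowly at 100 °C, or dimethylamine transfer may give the homodimer of 8. The fallback sets out from 6 and replaces neutral thermal amine exchange by ionic alkylation with an isolated quaternary ammonium electrophile. MeI in MeCN at rt gives 1-(3-butanoyl-4-hydroxy-6-methoxy-2,5-dimethylphenyl)-N,N,N-trimethylmethanaminium iodide F4. With 8 and K2CO3 in THF/MeOH at 0 °C to rt, F4 loses trimethylamine and C-alkylates the phenolate of 8, coming back to the route at 10.

Further compounds
F1 | step 2 | 2,5-dimethylbenzene-1,3-diol | Cc1cc(O)c(C)c(O)c1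
F2 | step 2 | 1-(2,4-dihydroxy-3,6-dimethylphenyl)butan-1-one | CCCC(=O)c1c(O)c(C)c(O)cc1C
F3 | step 3 | 1-[3-(chloromethyl)-6-hydroxy-4-methoxy-2,5-dimethylphenyl]butan-1-one | CCCC(=O)c1c(C)c(CCl)c(OC)c(C)c1O
F4 | step 5 | 1-(3-butanoyl-4-hydroxy-6-methoxy-2,5-dimethylphenyl)-N,N,N-trimethylmethanaminium iodide | CCCC(=O)c1c(C)c(C[N+](C)(C)C)c(OC)c(C)c1O.[I-]
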